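The route rests on reading methylcyclohexene ring A as a former 4,4-disubstituted cyclohexa-2,5-dienone: the prenyl-bearing quaternary carbon Ca sits para to the methyl-bearing carbon C6, flanked by Cb and Cc, and the C1/C4 carbonyls of ene-dione ring B form a 1,4-dicarbonyl retron that ends at Cb. A chiral triazolylidene turns the aldehyde of an achiral 4-(4-oxobutanoyl)-4-prenyl dienone into an acyl-anion equivalent that adds to one enantiotopic β-carbon, closing ring B and setting Ca in a single operation. The surviving enone then takes the aryl group at Cc and delivers the methyl alkene; the arene is finally bridged to Cb through its enolate.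

Key step: step 5

Remarks on the chemistry (one line each):
- Labels: ring A = Ca–Cb–C5–C6–C7–Cc, ring B = Ca–C1(=O)–C2–C3–C4(=O)–Cb, ring C = arene; the beta face of ring A carries prenyl, the alpha face carries C1.
- A para-alkoxy group on the benzoate would sit on the sp3 carbon of the Birch 1,4-dihydro product and is prone to reductive loss, so benzoic acid is used and the ring oxygen comes from bis-allylic oxidation.
- In the cis-fused bicycle ring B covers the alpha face of Cc, where the aryl group must enter, so Cb (re-formed later through its enolate) is first epimerised to the trans ring fusion.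
- The starting materials 1, 2, 5 and 13 and (2,5-dimethoxyphenyl)magnesium bromide (used in one fallback) are taken to be commercial.

Step 1
Reactants: 1 benzoic acid; 2 1-bromo-3-methylbut-2-ene (prenyl bromide)
Product: 4 1-(3-methylbut-2-en-1-yl)cyclohexa-2,5-diene-1-carboxylic acid, via dilithium dienediolate 3 (not isolated)
Conditions: Li, NH3(l)/THF, −78 °C; then 2; NH4Cl, then aq. HCl
Reagents that add atoms: none
Why: Dissolving-metal reduction gives the 1,4-dihydro dianion, which the allylic bromide alkylates at the carboxylate-bearing carbon (Birch reductive alkylation), creating the quaternary, not yet stereogenic Ca.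

Step 2
Reactants: 4 1-(3-methylbut-2-en-1-yl)cyclohexa-2,5-diene-1-carboxylic acid; 5 2-(2-bromoethyl)-1,3-dioxolane
Product: 8 3-(1,3-dioxolan-2-yl)-1-[1-(3-methylbut-2-en-1-yl)cyclohexa-2,5-dien-1-yl]propan-1-one, via 1-(3-methylbut-2-en-1-yl)cyclohexa-2,5-diene-1-carbonyl chloride 6 (not isolated), via [2-(1,3-dioxolan-2-yl)ethyl]magnesium bromide 7 (not isolated)
Conditions: (COCl)2, cat. DMF, CH2Cl2, 0 → 23 °C; separately 5, Mg, THF, ≤30 °C; combine, Fe(acac)3 (3 mol%), THF, −78 °C
Reagents that add atoms: none
Why: The acid chloride couples once with the Grignard reagent under iron catalysis at low temperature (iron-catalysed acylation of a Grignard reagent), and the neopentyl-type ketone formed resists a second addition.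

Step 3
Reactants: 8 3-(1,3-dioxolan-2-yl)-1-[1-(3-methylbut-2-en-1-yl)cyclohexa-2,5-dien-1-yl]propan-1-one
Product: 9 4-[3-(1,3-dioxolan-2-yl)propanoyl]-4-(3-methylbut-2-en-1-yl)cyclohexa-2,5-dien-1-one
Conditions: Rh2(cap)4 (1 mol%), t-BuOOH (in decane), ClCH2CH2Cl, 40 °C
Reagents that add atoms: tert-butyl hydroperoxide, CC(C)(C)OO
Why: The doubly allylic ring CH2 holds the weakest C–H bonds of the molecule, so base-free hydroperoxide oxidation (bis-allylic oxidation of a Birch diene) should convert it selectively into the dienone carbonyl.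

Step 4
Reactants: 9 4-[3-(1,3-dioxolan-2-yl)propanoyl]-4-(3-methylbut-2-en-1-yl)cyclohexa-2,5-dien-1-one
Product: 10 4-[1-(3-methylbut-2-en-1-yl)-4-oxocyclohexa-2,5-dien-1-yl]-4-oxobutanal (achiral Stetter precursor)
Conditions: 1 M aq. HCl, THF, 23 °C
Reagents that add atoms: water, O
Why: Dilute aqueous acid cleaves the dioxolane (acetal hydrolysis) while the blocked dienone and the trisubstituted alkene are left alone, since no basic nucleophile is present that could cleave the acyl group from Ca.

Step 5
Reactants: 10 4-[1-(3-methylbut-2-en-1-yl)-4-oxocyclohexa-2,5-dien-1-yl]-4-oxobutanal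
Product: 11 (4aR,8aS)-8a-(3-methylbut-2-en-1-yl)-2,3,4a,5-tetrahydronaphthalene-1,4,6(8aH)-trione (cis-fused; Ca = C8a, Cb = C4a)
Conditions: chiral aminoindanol-derived N-pentafluorophenyl triazolium tetrafluoroborate (20 mol%, antipode chosen to deliver the (8aS) centre), KHMDS (20 mol%), toluene, 23 °C
Reagents that add atoms: none
Why: The free carbene adds to the aldehyde and proton transfer gives a hydroxy-enamine, an acyl-anion equivalent at C4, which attacks the β-carbon Cb of one enone arm; proton transfer and loss of the carbene then release the 1,4-diketone. This is the intramolecular asymmetric Stetter reaction, in the form established for desymmetrising 4,4-disubstituted cyclohexadienones. Ring B closes in a 6-exo-trig mode. Ca becomes stereogenic because the chiral carbene distinguishes the two enantiotopic enone arms, and Cb is set by the three-atom tether, which can deliver C4 only to the face on which C1 sits (cis fusion). The step needs acyl-anion addition to outrun aldol and Michael reactions of the enolisable keto-aldehyde; the nearly base-free carbene conditions and the proximity of the acceptor should secure this. The hindered C1 ketone and the prenyl alkene offer the catalyst no competing site.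

Step 6
Reactants: 11 (4aR,8aS)-8a-(3-methylbut-2-en-1-yl)-2,3,4a,5-tetrahydronaphthalene-1,4,6(8aH)-trione
Product: 12 (4aS,8aS)-8a-(3-methylbut-2-en-1-yl)-2,3,4a,5-tetrahydronaphthalene-1,4,6(8aH)-trione (trans-fused)
Conditions: DBU (0.2 equiv), toluene, 23 °C; chromatographic separation, cis isomer resubmitted
Reagents that add atoms: none
Why: Cb–H is alpha to the C4 ketone, so amine-mediated enolisation (base-catalysed epimerisation) should interconvert the two ring-fusion isomers and reprotonation sets Cb; the trans isomer, with prenyl axial on ring A and the alpha face of Cc uncovered, is taken on.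

Step 7
Reactants: 13 2-bromo-1,4-dimethoxybenzene
Product: 15 2-bromo-3-iodo-1,4-dimethoxybenzene, via (2-bromo-3,6-dimethoxyphenyl)lithium 14 (not isolated)
Conditions: LDA, THF, −78 °C; then I2, −78 °C
Reagents that add atoms: iodine, [I][I]
Why: LDA removes the most acidic ring proton, the one flanked by bromine and methoxy (directed ortho-lithiation), and the aryllithium is iodinated at −78 °C before it can lose LiBr.

Step 8
Reactants: 12 (4aS,8aS)-8a-(3-methylbut-2-en-1-yl)-2,3,4a,5-tetrahydronaphthalene-1,4,6(8aH)-trione; 15 2-bromo-3-iodo-1,4-dimethoxybenzene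
Product: 18 trans-fused 8-(2-bromo-3,6-dimethoxyphenyl)-8a-(3-methylbut-2-en-1-yl)-6-(trimethylsilyloxy)-2,3,4a,5,8,8a-hexahydronaphthalene-1,4-dione (aryl at Cc on the alpha face, anti to prenyl), via (2-bromo-3,6-dimethoxyphenyl)magnesium chloride 16 (not isolated), via chloromagnesium bis(2-bromo-3,6-dimethoxyphenyl)cuprate 17 (not isolated)
Conditions: 15, i-PrMgCl·LiCl, THF, −40 °C; CuBr·SMe2 (0.5 equiv per aryl), −78 °C; TMSCl, then 12, −78 → −40 °C; Et3N, aq. NaHCO3
Reagents that add atoms: chlorotrimethylsilane, C[Si](C)(C)Cl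
Why: Iodine–magnesium exchange spares the bromide and the derived cuprate adds to the enone under TMSCl activation (organocuprate conjugate addition with enolate silylation); attack should be axial and anti to the axial angular prenyl group of the trans-fused bicycle, as in additions to angular-methyl steroidal 1-en-3-ones, which sets Cc with the aryl group on the alpha face and fixes the enol ether between C6 and C7.

Step 9
Reactants: 18 trans-fused 8-(2-bromo-3,6-dimethoxyphenyl)-8a-(3-methylbut-2-en-1-yl)-6-(trimethylsilyloxy)-2,3,4a,5,8,8a-hexahydronaphthalene-1,4-dione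
Product: 19 trans-fused 8-(2-bromo-3,6-dimethoxyphenyl)-8a-(3-methylbut-2-en-1-yl)-1,4-dioxo-1,2,3,4,4a,5,8,8a-octahydronaphthalen-6-yl trifluoromethanesulfonate
Conditions: CsF, PhNTf2, DME, 23 °C
Reagents that add atoms: N-phenylbis(trifluoromethanesulfonimide), O=S(=O)(N(c1ccccc1)S(=O)(=O)C(F)(F)F)C(F)(F)F
Why: Fluoride cleaves the O–Si bond and the regiodefined enolate is triflated in the same flask before it can equilibrate with the other ketones (desilylative enol triflation), the stereocentres being untouched.

Step 10
Reactants: 19 trans-fused 8-(2-bromo-3,6-dimethoxyphenyl)-8a-(3-methylbut-2-en-1-yl)-1,4-dioxo-1,2,3,4,4a,5,8,8a-octahydronaphthalen-6-yl trifluoromethanesulfonate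
Product: 20 trans-fused 8-(2-bromo-3,6-dimethoxyphenyl)-6-methyl-8a-(3-methylbut-2-en-1-yl)-2,3,4a,5,8,8a-hexahydronaphthalene-1,4-dione
Conditions: MeZnCl, Pd(PPh3)4 (5 mol%), THF, 23 °C
Reagents that add atoms: methylzinc chloride, C[Zn]Cl
Why: The vinyl triflate should add oxidatively to zerovalent palladium at room temperature far faster than the hindered, electron-rich aryl bromide, and methylzinc chloride tolerates the two ketones (Negishi coupling).

Step 11
Reactants: 20 trans-fused 8-(2-bromo-3,6-dimethoxyphenyl)-6-methyl-8a-(3-methylbut-2-en-1-yl)-2,3,4a,5,8,8a-hexahydronaphthalene-1,4-dione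
Product: 22 8-(2-bromo-3,6-dimethoxyphenyl)-6-methyl-8a-(3-methylbut-2-en-1-yl)-4a,5,8,8a-tetrahydronaphthalene-1,4-dione (ring B ene-dione; Cb drawn trans, labile and of no consequence), via bis(trimethylsilyl) dienol ether 21 (not isolated)
Conditions: TMSOTf, Et3N, CH2Cl2, −78 → 0 °C; then DDQ, 0 °C
Reagents that add atoms: none
Why: Both ring B ketones are O-silylated towards C2 and C3 to give a 1,4-bis(silyloxy)-1,3-diene, which DDQ should oxidise to the ene-dione in the way a hydroquinone bis-silyl ether gives a quinone (silyl dienol ether dehydrogenation), ring A no longer holding a second 1,4-dicarbonyl unit.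

Step 12
Reactants: 22 8-(2-bromo-3,6-dimethoxyphenyl)-6-methyl-8a-(3-methylbut-2-en-1-yl)-4a,5,8,8a-tetrahydronaphthalene-1,4-dione
Product: 24 bis(methyl ether) of the target (arene bridging Cb and Cc on the alpha face; C4 now on the beta face of Cb), via potassium dienolate 23 (not isolated)
Conditions: KHMDS (1.05 equiv), toluene, −78 °C; then Pd[P(t-Bu)3]2 (10 mol%), 70 °C
Reagents that add atoms: none
Why: Cb–H is now the only acidic proton, and its preformed dienolate is arylated by the tethered aryl bromide through oxidative addition, a six-membered palladacycle and C–C reductive elimination (intramolecular palladium-catalysed ketone alpha-arylation); because Cc holds the aryl group on the alpha face, the new bond at Cb can only form there, which sets Cb and turns C4 to the beta face.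

Step 13
Reactants: 24 bis(methyl ether) of the target
Product: 26 CNP0166383.1 (target; Ca S, Cb R, Cc R), via benzoquinone 25 (not isolated)
Conditions: (NH4)2Ce(NO3)6, MeCN/H2O, 0 °C; then aq. Na2S2O4, EtOAc, 23 °C
Reagents that add atoms: water, O
Why: Tetravalent cerium oxidises the para-dimethoxyarene to the quinone with loss of methanol (oxidative demethylation), and dithionite should reduce the quinone, the most easily reduced group present, to the hydroquinone without touching the ene-dione or the alkenes.

Compound list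
1 | benzoic acid | O=C(O)c1ccccc1 | starting material
2 | 1-bromo-3-methylbut-2-ene (prenyl bromide) | CC(C)=CCBr | starting material
3 | dilithium (cyclohexa-2,5-dien-1-ylidene)methanediolate | [Li+].[Li+].[O-]C([O-])=C1C=CCC=C1 | intermediate
4 | 1-(3-methylbut-2-en-1-yl)cyclohexa-2,5-diene-1-carboxylic acid | CC(C)=CCC1(C=CCC=C1)C(=O)O | intermediate
5 | 2-(2-bromoethyl)-1,3-dioxolane | BrCCC1OCCO1 | starting material
6 | 1-(3-methylbut-2-en-1-yl)cyclohexa-2,5-diene-1-carbonyl chloride | CC(C)=CCC1(C=CCC=C1)C(Cl)=O | intermediate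
7 | [2-(1,3-dioxolan-2-yl)ethyl]magnesium bromide | Br[Mg]CCC1OCCO1 | intermediate
8 | 3-(1,3-dioxolan-2-yl)-1-[1-(3-methylbut-2-en-1-yl)cyclohexa-2,5-dien-1-yl]propan-1-one | CC(C)=CCC1(C=CCC=C1)C(=O)CCC1OCCO1 | intermediate
9 | 4-[3-(1,3-dioxolan-2-yl)propanoyl]-4-(3-methylbut-2-en-1-yl)cyclohexa-2,5-dien-1-one | CC(C)=CCC1(C=CC(=O)C=C1)C(=O)CCC1OCCO1 | intermediate
10 | 4-[1-(3-methylbut-2-en-1-yl)-4-oxocyclohexa-2,5-dien-1-yl]-4-oxobutanal | CC(C)=CCC1(C=CC(=O)C=C1)C(=O)CCC=O | intermediate
11 | (4aR,8aS)-8a-(3-methylbut-2-en-1-yl)-2,3,4a,5-tetrahydronaphthalene-1,4,6(8aH)-trione (cis-fused) | CC(C)=CC[C@@]12C(=O)CCC(=O)[C@@H]1CC(=O)C=C2 | intermediate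
12 | (4aS,8aS)-8a-(3-methylbut-2-en-1-yl)-2,3,4a,5-tetrahydronaphthalene-1,4,6(8aH)-trione (trans-fused) | CC(C)=CC[C@@]12C(=O)CCC(=O)[C@H]1CC(=O)C=C2 | intermediate
13 | 2-bromo-1,4-dimethoxybenzene | COc1ccc(OC)c(Br)c1 | starting material
14 | (2-bromo-3,6-dimethoxyphenyl)lithium | COc1ccc(OC)c([Li])c1Br | intermediate
15 | 2-bromo-3-iodo-1,4-dimethoxybenzene | COc1ccc(OC)c(I)c1Br | intermediate
16 | (2-bromo-3,6-dimethoxyphenyl)magnesium chloride | COc1ccc(OC)c([Mg]Cl)c1Br | intermediate
17 | chloromagnesium bis(2-bromo-3,6-dimethoxyphenyl)cuprate | COc1ccc(OC)c([Cu-]c2c(Br)c(OC)ccc2OC)c1Br.[Mg+]Cl | intermediate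
18 | trans-fused silyl enol ether, aryl at Cc anti to prenyl | CC(C)=CC[C@@]12C(=O)CCC(=O)[C@H]1CC(O[Si](C)(C)C)=C[C@@H]2c1c(Br)c(OC)ccc1OC | intermediate
19 | trans-fused enol triflate, aryl at Cc anti to prenyl | CC(C)=CC[C@@]12C(=O)CCC(=O)[C@H]1CC(OS(=O)(=O)C(F)(F)F)=C[C@@H]2c1c(Br)c(OC)ccc1OC | intermediate
20 | trans-fused 8-(2-bromo-3,6-dimethoxyphenyl)-6-methyl-8a-(3-methylbut-2-en-1-yl)-2,3,4a,5,8,8a-hexahydronaphthalene-1,4-dione | CC(C)=CC[C@@]12C(=O)CCC(=O)[C@H]1CC(C)=C[C@@H]2c1c(Br)c(OC)ccc1OC | intermediate
21 | 1,4-bis(trimethylsilyloxy)-1,3-diene of 20 | CC(C)=CC[C@@]12C(O[Si](C)(C)C)=CC=C(O[Si](C)(C)C)[C@H]1CC(C)=C[C@@H]2c1c(Br)c(OC)ccc1OC | intermediate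
22 | 8-(2-bromo-3,6-dimethoxyphenyl)-6-methyl-8a-(3-methylbut-2-en-1-yl)-4a,5,8,8a-tetrahydronaphthalene-1,4-dione | CC(C)=CC[C@@]12C(=O)C=CC(=O)[C@H]1CC(C)=C[C@@H]2c1c(Br)c(OC)ccc1OC | intermediate
23 | potassium dienolate of 22 | CC(C)=CC[C@@]12C(=O)C=CC([O-])=C1CC(C)=C[C@@H]2c1c(Br)c(OC)ccc1OC.[K+] | intermediate
24 | bis(methyl ether) of the target | CC(C)=CC[C@@]12C(=O)C=CC(=O)[C@@]13CC(C)=C[C@@H]2c1c(OC)ccc(OC)c13 | intermediate
25 | benzoquinone corresponding to the target | CC(C)=CC[C@@]12C(=O)C=CC(=O)[C@@]13CC(C)=C[C@@H]2C4=C3C(=O)C=CC4=O | intermediate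
26 | CNP0166383.1 | CC(C)=CC[C@@]12C(=O)C=CC(=O)[C@@]13CC(C)=C[C@@H]2c1c(O)ccc(O)c13 | target

Total step count: 13. Longest linear sequence: 12 steps (steps 1–6 and 8–13, from benzoic acid); step 7 is a one-step side branch.

Steps most likely to fail

Step 5. The six-membered closure may be slow, so that enolisation-driven aldol or Michael pathways of the keto-aldehyde take over, or the carbene may discriminate the two enone arms poorly. The fallback sets out from 10 and gives up catalytic enantiocontrol: irradiation at 365 nm with (n-Bu4N)4W10O32 in MeCN abstracts the aldehyde hydrogen, and the acyl radical should close 6-exo onto the dienone on the tether face (photocatalytic hydroacylation) to give the racemic cis-fused trione F1. Preparative chromatography on a chiral stationary phase then returns the route to 11.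

Step 8. The doubly ortho-substituted aryl group may fail to transfer to the neopentyl-type β-carbon, or the organometallic may add to the saturated ketones instead. The fallback sets out from 12 and removes the ortho bromine from the nucleophile. Commercial (2,5-dimethoxyphenyl)magnesium bromide with catalytic CuBr·SMe2 and TMSCl should give the silyl enol ether F2. CsF/PhNTf2 converts it into the enol triflate F3, and MeZnCl/Pd(PPh3)4 into the methyl alkene F4. IBX in DMSO at 65 °C dehydrogenates ring B to the ene-dione F5, and (NH4)2Ce(NO3)6 gives the aryl-substituted benzoquinone F6. Mild base (K2CO3, MeCN) then lets the Cb dienolate add to the adjacent quinone carbon (intramolecular Michael addition) and tautomerisation gives the hydroquinone, so this line comes back to the route at 26.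

Step 12. Reductive elimination to the congested quaternary carbon may be outrun by Heck-type insertion into the ene-dione alkene or by hydrodebromination. The fallback sets out from 22 and reverses the polarity of the arene: (NH4)2Ce(NO3)6 oxidises the ring to the bromobenzoquinone F7, and K2CO3 in MeCN lets the Cb dienolate displace bromide by addition–elimination on the haloquinone. This comes back to the route at 25, which the dithionite treatment of step 13 reduces to 26.

Further compounds
F1 | step 5 | racemic cis-fused 8a-(3-methylbut-2-en-1-yl)-2,3,4a,5-tetrahydronaphthalene-1,4,6(8aH)-trione | CC(C)=CC[C@@]12C(=O)CCC(=O)[C@@H]1CC(=O)C=C2.CC(C)=CC[C@]12C(=O)CCC(=O)[C@H]1CC(=O)C=C2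
F2 | step 8 | trans-fused silyl enol ether bearing 2,5-dimethoxyphenyl at Cc anti to prenyl | CC(C)=CC[C@@]12C(=O)CCC(=O)[C@H]1CC(O[Si](C)(C)C)=C[C@@H]2c1cc(OC)ccc1OC
F3 | step 8 | corresponding enol triflate | CC(C)=CC[C@@]12C(=O)CCC(=O)[C@H]1CC(OS(=O)(=O)C(F)(F)F)=C[C@@H]2c1cc(OC)ccc1OC
F4 | step 8 | trans-fused 8-(2,5-dimethoxyphenyl)-6-methyl-8a-(3-methylbut-2-en-1-yl)-2,3,4a,5,8,8a-hexahydronaphthalene-1,4-dione | CC(C)=CC[C@@]12C(=O)CCC(=O)[C@H]1CC(C)=C[C@@H]2c1cc(OC)ccc1OC
F5 | step 8 | 8-(2,5-dimethoxyphenyl)-6-methyl-8a-(3-methylbut-2-en-1-yl)-4a,5,8,8a-tetrahydronaphthalene-1,4-dione | CC(C)=CC[C@@]12C(=O)C=CC(=O)[C@H]1CC(C)=C[C@@H]2c1cc(OC)ccc1OC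
F6 | step 8 | 2-substituted 1,4-benzoquinone derived from F5 | CC(C)=CC[C@@]12C(=O)C=CC(=O)[C@H]1CC(C)=C[C@@H]2C1=CC(=O)C=CC1=O
F7 | step 12 | 2-bromo-3-substituted 1,4-benzoquinone derived from 22 | CC(C)=CC[C@@]12C(=O)C=CC(=O)[C@H]1CC(C)=C[C@@H]2C1=C(Br)C(=O)C=CC1=O
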